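**Plan**

- Feature: in ring C (the pyranone) C3 is a lone CH between C2, which carries ring B and O1, and the C4 carbonyl. This one carbon can be delivered as a carbene to the enol-ether bond of a 2-aryl-3-siloxybenzofuran, whose C3 oxygen then becomes the C4 carbonyl oxygen.
- Retrosynthesis: the benzyl ether and a C3 bromine (left by the carbene) come off last. C2–C3 and C3–C4 of ring C are then cut together, contracting the pyranone to the benzofuran. The benzofuranone behind it is cut at C3–C3a (Friedel–Crafts acylation) and at O1–C2 (phenoxide alkylation).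
- Forward: ring A arrives complete as 2,3,4,5-tetramethoxyphenol, made from 2,3,4-trimethoxybenzaldehyde. Ring B arrives as a benzyl α-bromoarylacetate, made from 3-hydroxy-4-methoxyphenylacetic acid.
- Ether formation joins the two, the five-membered furanone ring closes next, and ring C arises last by enlargement of that five-membered ring to six.
- Stereochemistry: the target has no stereocentre. The one stereocentre of the intermediates (the carbon that becomes C2) is carried racemic and is erased on enol silylation.

Key step: step 11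

**Route**

Step 1
Reactants: 1 2,3,4-trimethoxybenzaldehyde
Product: 3 2,3,4-trimethoxyphenol, via aryl formate 2 (not isolated)
Conditions: mCPBA, CH2Cl2, 0 °C → rt; then K2CO3 (cat.), MeOH, rt, under N2
Reagents that add atoms: 3-chloroperoxybenzoic acid (O=C(OO)c1cccc(Cl)c1)
Why: Baeyer–Villiger oxidation in its Dakin-type variant, in which the aryl group of an electron-rich benzaldehyde migrates in preference to hydride and the resulting aryl formate is cleaved by mild methanolysis.

Step 2
Reactants: 3 2,3,4-trimethoxyphenol
Product: 4 1,2,3,4-tetramethoxybenzene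
Conditions: MeI, K2CO3, acetone, reflux
Reagents that add atoms: iodomethane (CI)
Why: Williamson ether synthesis on a phenoxide with an unhindered methylating agent.

Step 3
Reactants: 4 1,2,3,4-tetramethoxybenzene
Product: 6 2,3,4,5-tetramethoxybenzaldehyde, via iminium chloride 5 (not isolated)
Conditions: POCl3, DMF, 0 → 80 °C; then ice-water, rt
Reagents that add atoms: N,N-dimethylformamide (CN(C)C=O); water (O)
Why: Vilsmeier–Haack formylation; the two unsubstituted positions of 4 are equivalent by symmetry and each lies ortho to one methoxy group and para to another, so a single aldehyde should result after hydrolysis of the iminium salt.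

Step 4
Reactants: 6 2,3,4,5-tetramethoxybenzaldehyde
Product: 8 2,3,4,5-tetramethoxyphenol, via aryl formate 7 (not isolated)
Conditions: mCPBA (1.1 equiv), CH2Cl2, 0 °C → rt; then K2CO3 (cat.), MeOH, rt, under N2
Reagents that add atoms: 3-chloroperoxybenzoic acid (O=C(OO)c1cccc(Cl)c1)
Why: a second Baeyer–Villiger (Dakin-type) oxidation with aryl migration favoured by the ortho- and para-methoxy groups, followed by methanolysis of the formate under inert gas to spare the oxidation-prone phenol.

Step 5
Reactants: 9 3-hydroxy-4-methoxyphenylacetic acid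
Product: 10 benzyl 2-[3-(benzyloxy)-4-methoxyphenyl]acetate
Conditions: BnBr (2.5 equiv), K2CO3, DMF, 60 °C
Reagents that add atoms: benzyl bromide (BrCc1ccccc1)
Why: Williamson-type O-alkylation of both the carboxylate and the phenoxide in one operation, K2CO3 being too weak to enolise the ester.

Step 6
Reactants: 10 benzyl 2-[3-(benzyloxy)-4-methoxyphenyl]acetate
Product: 13 benzyl 2-bromo-2-[3-(benzyloxy)-4-methoxyphenyl]acetate (racemic), via lithium enolate 11 (not isolated), via ketene silyl acetal 12 (not isolated)
Conditions: LiN(SiMe3)2, THF, −78 °C; Me3SiCl; then NBS, −78 → 0 °C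
Reagents that add atoms: N-bromosuccinimide (O=C1CCC(=O)N1Br)
Why: electrophilic α-bromination of an ester through its ketene silyl acetal, which should react with N-bromosuccinimide at low temperature far faster than the alkoxy-substituted arene and avoids radical conditions that would attack the two benzylic O–CH2 positions; the new stereocentre is formed racemic.

Step 7
Reactants: 8 2,3,4,5-tetramethoxyphenol; 13 benzyl 2-bromo-2-[3-(benzyloxy)-4-methoxyphenyl]acetate
Product: 14 benzyl 2-[3-(benzyloxy)-4-methoxyphenyl]-2-(2,3,4,5-tetramethoxyphenoxy)acetate (racemic)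
Conditions: K2CO3, DMF, rt → 50 °C
Reagents that add atoms: none
Why: Williamson ether synthesis by SN2 displacement of an activated secondary α-bromo ester by the phenoxide of 8, a well-used entry to α-aryloxy arylacetates; the stereocentre stays racemic.

Step 8
Reactants: 14 benzyl 2-[3-(benzyloxy)-4-methoxyphenyl]-2-(2,3,4,5-tetramethoxyphenoxy)acetate
Product: 15 2-[3-(benzyloxy)-4-methoxyphenyl]-2-(2,3,4,5-tetramethoxyphenoxy)acetic acid (racemic)
Conditions: LiOH, THF/H2O, rt; then aq HCl to pH 3
Reagents that add atoms: lithium hydroxide ([Li+].[OH-])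
Why: saponification of the benzyl ester by hydroxide, which leaves the benzyl aryl ether and the diaryl-type ether untouched.

Step 9
Reactants: 15 2-[3-(benzyloxy)-4-methoxyphenyl]-2-(2,3,4,5-tetramethoxyphenoxy)acetic acid
Product: 17 2-[3-(benzyloxy)-4-methoxyphenyl]-4,5,6,7-tetramethoxy-1-benzofuran-3(2H)-one (racemic), via mixed trifluoroacetic anhydride 16 (not isolated)
Conditions: (CF3CO)2O (1.5 equiv), CH2Cl2, 0 °C → rt, under Ar; aq NaHCO3 work-up
Reagents that add atoms: none
Why: intramolecular Friedel–Crafts acylation through the mixed trifluoroacetic anhydride, which closes the five-membered ring at the only unsubstituted position of ring A (ortho to the ether oxygen and to one methoxy group, para to another) without a strong Lewis acid that would cleave the benzyl ether or favour decarbonylation of a free α-aryloxy acylium ion.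

Step 10
Reactants: 17 2-[3-(benzyloxy)-4-methoxyphenyl]-4,5,6,7-tetramethoxy-1-benzofuran-3(2H)-one
Product: 18 2-[3-(benzyloxy)-4-methoxyphenyl]-3-[(tert-butyldimethylsilyl)oxy]-4,5,6,7-tetramethoxy-1-benzofuran
Conditions: TBSOTf, Et3N, CH2Cl2, 0 °C
Reagents that add atoms: tert-butyldimethylsilyl trifluoromethanesulfonate (CC(C)(C)[Si](C)(C)OS(=O)(=O)C(F)(F)F)
Why: O-silylation of an enolisable ketone with a silyl triflate and an amine base, here driven by aromatisation to the benzofuran; the racemic stereocentre at C2 disappears.

Step 11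
Reactants: 18 2-[3-(benzyloxy)-4-methoxyphenyl]-3-[(tert-butyldimethylsilyl)oxy]-4,5,6,7-tetramethoxy-1-benzofuran; 19 bromoform
Product: 22 3-bromo-2-[3-(benzyloxy)-4-methoxyphenyl]-5,6,7,8-tetramethoxy-4H-chromen-4-one, via dibromocyclopropane 20 (not isolated), via siloxybenzopyrylium bromide 21 (not isolated)
Conditions: KOtBu (1.5 equiv), 19 (1.5 equiv, slow addition), toluene, −20 °C → rt; then H2O
Reagents that add atoms: none
Why: Proposed new method: dibromocarbene, formed by α-elimination from 19 and KOtBu, should add in a [2+1] cheletropic step to the C2=C3 bond of 18 to give the cis-fused dibromocyclopropane 20; the closest known reaction types are the dihalocarbene one-carbon ring expansion of cyclic silyl enol ethers to 2-halo-enones and the Ciamician–Dennstedt expansion of pyrroles and indoles to 3-halopyridines and 3-haloquinolines, neither of which has been applied to a 2-aryl-3-siloxybenzofuran. Ionisation of the endo C–Br bond of 20 is coupled to disrotatory two-electron electrocyclic cleavage of the old C2–C3 bond (Woodward–Hoffmann–DePuy rule) and is assisted by the lone pairs on O1 and on the siloxy oxygen, so the six-membered ring arises by enlargement of the furan and not by a cyclisation, both new bonds (C2–C3 and C3–C4 in flavone numbering) having been made in the carbene addition. The resulting 3-bromo-4-siloxybenzopyrylium bromide 21 is an aromatic cation, and attack of bromide at silicon should release the pyranone carbonyl of 22. No stereocentre is created in 22; the two stereocentres of 20 are necessarily cis and are lost on ring opening. The step needs chemoselectivity for the enol ether bond over the two arene rings and the benzyl ether, which should be secured by the double oxygen donation at C2=C3, by the fully substituted ring A and by the low reactivity of simple alkoxyarenes towards dihalocarbenes; the bulky tert-butyldimethylsilyl group is chosen so that the enol ether survives KOtBu until the carbene has added.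

Step 12
Reactants: 22 3-bromo-2-[3-(benzyloxy)-4-methoxyphenyl]-5,6,7,8-tetramethoxy-4H-chromen-4-one
Product: 24 3'-demethylnobiletin, via benzyl-protected flavone 23 (not isolated)
Conditions: H2 (1 atm), Pd/C, NaOAc, EtOAc/MeOH, rt; stopped when 22 and 23 are consumed
Reagents that add atoms: none
Why: catalytic hydrogenolysis over Pd/C, in which the vinylic C–Br bond should be cleaved first (hydrodehalogenation, NaOAc taking up the HBr) and the benzyl aryl ether then loses toluene, while the chromone C2=C3 bond, a vinylogous ester, is reduced much more slowly at one atmosphere.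

**Compound list**

1 | 2,3,4-trimethoxybenzaldehyde | COc1ccc(C=O)c(OC)c1OC | starting material
2 | 2,3,4-trimethoxyphenyl formate | COc1ccc(OC=O)c(OC)c1OC | intermediate
3 | 2,3,4-trimethoxyphenol | COc1ccc(O)c(OC)c1OC | intermediate
4 | 1,2,3,4-tetramethoxybenzene | COc1ccc(OC)c(OC)c1OC | intermediate
5 | N,N-dimethyl-(2,3,4,5-tetramethoxyphenyl)methaniminium chloride | COc1cc(C=[N+](C)C)c(OC)c(OC)c1OC.[Cl-] | intermediate
6 | 2,3,4,5-tetramethoxybenzaldehyde | COc1cc(C=O)c(OC)c(OC)c1OC | intermediate
7 | 2,3,4,5-tetramethoxyphenyl formate | COc1cc(OC=O)c(OC)c(OC)c1OC | intermediate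
8 | 2,3,4,5-tetramethoxyphenol | COc1cc(O)c(OC)c(OC)c1OC | intermediate
9 | 3-hydroxy-4-methoxyphenylacetic acid | COc1ccc(CC(=O)O)cc1O | starting material
10 | benzyl 2-[3-(benzyloxy)-4-methoxyphenyl]acetate | COc1ccc(CC(=O)OCc2ccccc2)cc1OCc1ccccc1 | intermediate
11 | lithium enolate of 10 | COc1ccc(C=C([O-])OCc2ccccc2)cc1OCc1ccccc1.[Li+] | intermediate
12 | benzyl trimethylsilyl ketene acetal of 10 (double-bond geometry not defined) | COc1ccc(C=C(O[Si](C)(C)C)OCc2ccccc2)cc1OCc1ccccc1 | intermediate
13 | benzyl 2-bromo-2-[3-(benzyloxy)-4-methoxyphenyl]acetate (racemic) | COc1ccc(C(Br)C(=O)OCc2ccccc2)cc1OCc1ccccc1 | intermediate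
14 | benzyl 2-[3-(benzyloxy)-4-methoxyphenyl]-2-(2,3,4,5-tetramethoxyphenoxy)acetate (racemic) | COc1ccc(C(Oc2cc(OC)c(OC)c(OC)c2OC)C(=O)OCc2ccccc2)cc1OCc1ccccc1 | intermediate
15 | 2-[3-(benzyloxy)-4-methoxyphenyl]-2-(2,3,4,5-tetramethoxyphenoxy)acetic acid (racemic) | COc1ccc(C(Oc2cc(OC)c(OC)c(OC)c2OC)C(=O)O)cc1OCc1ccccc1 | intermediate
16 | mixed anhydride of acid 15 and trifluoroacetic acid (racemic) | COc1ccc(C(Oc2cc(OC)c(OC)c(OC)c2OC)C(=O)OC(=O)C(F)(F)F)cc1OCc1ccccc1 | intermediate
17 | 2-[3-(benzyloxy)-4-methoxyphenyl]-4,5,6,7-tetramethoxy-1-benzofuran-3(2H)-one (racemic) | COc1ccc(C2Oc3c(OC)c(OC)c(OC)c(OC)c3C2=O)cc1OCc1ccccc1 | intermediate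
18 | 2-[3-(benzyloxy)-4-methoxyphenyl]-3-[(tert-butyldimethylsilyl)oxy]-4,5,6,7-tetramethoxy-1-benzofuran | COc1ccc(-c2oc3c(OC)c(OC)c(OC)c(OC)c3c2O[Si](C)(C)C(C)(C)C)cc1OCc1ccccc1 | intermediate
19 | bromoform | BrC(Br)Br | starting material
20 | 1,1-dibromo-1a-[3-(benzyloxy)-4-methoxyphenyl]-6b-[(tert-butyldimethylsilyl)oxy]-3,4,5,6-tetramethoxy-1a,6b-dihydro-1H-cyclopropa[b][1]benzofuran (racemic, cis-fused) | COc1ccc(C23Oc4c(OC)c(OC)c(OC)c(OC)c4C2(O[Si](C)(C)C(C)(C)C)C3(Br)Br)cc1OCc1ccccc1 | intermediate
21 | 3-bromo-2-[3-(benzyloxy)-4-methoxyphenyl]-4-[(tert-butyldimethylsilyl)oxy]-5,6,7,8-tetramethoxychromenylium bromide | COc1ccc(-c2[o+]c3c(OC)c(OC)c(OC)c(OC)c3c(O[Si](C)(C)C(C)(C)C)c2Br)cc1OCc1ccccc1.[Br-] | intermediate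
22 | 3-bromo-2-[3-(benzyloxy)-4-methoxyphenyl]-5,6,7,8-tetramethoxy-4H-chromen-4-one | COc1ccc(-c2oc3c(OC)c(OC)c(OC)c(OC)c3c(=O)c2Br)cc1OCc1ccccc1 | intermediate
23 | 2-[3-(benzyloxy)-4-methoxyphenyl]-5,6,7,8-tetramethoxy-4H-chromen-4-one | COc1ccc(-c2cc(=O)c3c(OC)c(OC)c(OC)c(OC)c3o2)cc1OCc1ccccc1 | intermediate
24 | 3'-demethylnobiletin, 2-(3-hydroxy-4-methoxyphenyl)-5,6,7,8-tetramethoxy-4H-chromen-4-one | COc1ccc(-c2cc(=O)c3c(OC)c(OC)c(OC)c(OC)c3o2)cc1O | target

**Step count and risks**

Total step count: 12. Longest linear sequence: 10 steps (from 1 through steps 1–4 and 7–12); the ring B branch from 9 runs 8 steps (5–12).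

Steps most likely to fail:

Step 11 (the unprecedented step). The carbene may add too slowly to the hindered, tetrasubstituted enol ether bond. tert-Butoxide would then strip the silyl group first and the freed enolate would be dibromomethylated at C2. The base might also open the pyranone once it has formed. The fallback builds ring C by the classical chalcone route and sets out from phenol 8. C-Acetylation of 8 at its only free position with acetic anhydride and BF3·OEt2 (Fries-type) should give 1-(2-hydroxy-3,4,5,6-tetramethoxyphenyl)ethan-1-one F1. Claisen–Schmidt condensation of this ketone with commercial 3-benzyloxy-4-methoxybenzaldehyde (KOH, EtOH) should give (E)-3-[3-(benzyloxy)-4-methoxyphenyl]-1-(2-hydroxy-3,4,5,6-tetramethoxyphenyl)prop-2-en-1-one F2. Oxidative cyclisation of the chalcone with catalytic iodine in DMSO at 120 °C (oxa-Michael addition, then dehydrogenation) should give flavone 23, where the route is rejoined. Hydrogenolysis under the conditions of step 12 then has only the benzyl group to remove and should give 24.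

Step 9. The activated acyl group may lose carbon monoxide, because the cation left behind is stabilised by the aryloxy oxygen and by the 4-methoxyphenyl ring, or the acid liberated may cleave the benzyl ether. The fallback makes the C3–C3a bond first and the O1–C2 bond last, and sets out from phenol 8 and acid 9. Heating the two in BF3·OEt2 (C-acylation of the phenol by the arylacetic acid, no α-oxygen on the acyl group) should give 1-(2-hydroxy-3,4,5,6-tetramethoxyphenyl)-2-(3-hydroxy-4-methoxyphenyl)ethan-1-one F3. Benzylation of the ring B phenol, which is not hydrogen-bonded to the ketone (BnBr 1 equiv, K2CO3, acetone), should give 2-[3-(benzyloxy)-4-methoxyphenyl]-1-(2-hydroxy-3,4,5,6-tetramethoxyphenyl)ethan-1-one F4. Bromination at the doubly activated methylene with PhNMe3Br3 in THF should give 2-bromo-2-[3-(benzyloxy)-4-methoxyphenyl]-1-(2-hydroxy-3,4,5,6-tetramethoxyphenyl)ethan-1-one F5. Intramolecular O-alkylation of this bromide with K2CO3 in acetone should close the furanone and return to the route at 17.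

Step 6. The electron-rich arene may be brominated in competition, or unreacted enolate may couple with bromo ester already formed. The fallback replaces the bromide by a carbenoid and sets out from ester 10. Diazo transfer with 4-acetamidobenzenesulfonyl azide and DBU in MeCN should give benzyl 2-diazo-2-[3-(benzyloxy)-4-methoxyphenyl]acetate F6. Rh2(OAc)4-catalysed O–H insertion of the derived carbenoid into phenol 8 in CH2Cl2 should give ether 14 directly, where the route is rejoined; bromide 13 and step 7 are then not needed.

**Further compounds**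

F1 | step 11 | 1-(2-hydroxy-3,4,5,6-tetramethoxyphenyl)ethan-1-one | CC(=O)c1c(O)c(OC)c(OC)c(OC)c1OC
F2 | step 11 | (E)-3-[3-(benzyloxy)-4-methoxyphenyl]-1-(2-hydroxy-3,4,5,6-tetramethoxyphenyl)prop-2-en-1-one | COc1ccc(/C=C/C(=O)c2c(O)c(OC)c(OC)c(OC)c2OC)cc1OCc1ccccc1
F3 | step 9 | 1-(2-hydroxy-3,4,5,6-tetramethoxyphenyl)-2-(3-hydroxy-4-methoxyphenyl)ethan-1-one | COc1ccc(CC(=O)c2c(O)c(OC)c(OC)c(OC)c2OC)cc1O
F4 | step 9 | 2-[3-(benzyloxy)-4-methoxyphenyl]-1-(2-hydroxy-3,4,5,6-tetramethoxyphenyl)ethan-1-one | COc1ccc(CC(=O)c2c(O)c(OC)c(OC)c(OC)c2OC)cc1OCc1ccccc1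
F5 | step 9 | 2-bromo-2-[3-(benzyloxy)-4-methoxyphenyl]-1-(2-hydroxy-3,4,5,6-tetramethoxyphenyl)ethan-1-one (racemic) | COc1ccc(C(Br)C(=O)c2c(O)c(OC)c(OC)c(OC)c2OC)cc1OCc1ccccc1
F6 | step 6 | benzyl 2-diazo-2-[3-(benzyloxy)-4-methoxyphenyl]acetate | COc1ccc(C(=[N+]=[N-])C(=O)OCc2ccccc2)cc1OCc1ccccc1
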